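A leftover is certain in this flask from the charge: reagent at 0.700 M stands below starting material at 1.0 M, so reagent is the limiting reagent and starting material is the leftover. How much is left depends on how the reagent divides between the cycle and the homo dimer, and the orders asked for depend on the same division.

starting material 1.0 M; reagent 0.700 M; free catalyst 20 mM

    catalyst intermediate C → catalyst intermediate D (k1 = 0.0391 min⁻¹)
    catalyst intermediate A ⇌ catalyst intermediate B (K2 = 2.4, k2 = 3.43 min⁻¹)
    starting material + free catalyst → catalyst intermediate A (k3 = 0.179 M⁻¹ min⁻¹)
    catalyst intermediate D → free catalyst + target (k4 = 0.0461 min⁻¹)
    reagent + catalyst intermediate B ⇌ catalyst intermediate C (K5 = 0.54 M⁻¹, k5 = 0.0122 M⁻¹ min⁻¹)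
    2 reagent → homo dimer (k6 = 1.45 × 10⁻⁴ M⁻¹ min⁻¹)

1. apparent order in reagent when 30% of the starting material are converted (percent change of the rate of making target for one percent more reagent charged)
2. apparent order in free catalyst when 30% of the starting material are converted (percent change of the rate of making target for one percent more free catalyst charged)

I take catalyst intermediates A and B as the resting state, equilibrated because step 2 runs at 4900 d⁻¹, far faster than step 1 at 56 d⁻¹. Reagent then enters the cycle at κ·c(catalyst)·c(reagent), with κ = 0.00546 M⁻¹ min⁻¹.

Two extreme versions can be solved in the head. Without the homo dimer, the flask is pseudo-first-order in reagent with half-life 4.41 d, and the whole 0.700 M becomes target. Without the cycle, reagent falls at second order with first half-life 3.42 d, and no target forms. These half-lives are close, so the real flask lies well between the two.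

Each reagent through the cycle costs a·c(reagent) more as dimer, a selectivity factor with a = 2.66 M⁻¹. Integrating gives 1 + a·c = (1 + a·c₀)·exp(−a·p), where p is the reagent passed through the cycle. Setting c to zero gives the reagent-limited yield, ln(1 + a·c₀)/a = 0.395 M.

At 30% conversion, p is about 0.280 M, less than the 0.300 M of starting material converted, because about 20 mM of it sits on the catalyst as intermediates. So c(reagent) is 0.135 M. Differentiating at fixed conversion, with the rate proportional to c(reagent) and p falling by what extra catalyst holds, I get an order in reagent of (c₀/c)·exp(−a·p) = 2.46 and an order in free catalyst of 2.56.

The forecast gives 2.4 in reagent, below mine, and 2.7 in free catalyst, above mine, on this ground: “Dimerisation competes strongly with turnover”.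

The simulation gives 2.4 and 2.7, the forecast's values. At 250 d the flask holds target at 38.0% of the starting material charged, close to the reagent-limited yield of 39.5%, with reagent at 0%, starting material at 60.0% and homo dimer at 0.160 M.

(The numbers of this flask are those of an exercise; what happens was integrated by code.)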